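**Strategy.** Everything rests on reading the quaternary C4 of ring A, with its equatorial C18 methyl and axial C19 carboxyl, as the product of an epoxide-to-aldehyde 1,2-shift in which C19 was first a ring member. The precursor is a trans-fused A-homo bicycle whose seven-membered ring (C1–C2–C3–C19–C4–C5–C10) carries a β-epoxide across C4–C19. A bulky aluminium Lewis acid ionises C4–O and C3 migrates from C19 to C4. This one operation contracts the ring to six atoms, sets C4 by inversion and expels C19 as the axial formyl group. The bicycle comes from (+)-verbenone, whose carbons map onto ring B, C20, C4 and C18.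

Key step: step 8

Remark on the chemistry: labdane numbering is used for every intermediate (C19 is the carbon that ends as the carboxyl group). α means the face opposite to the C20 methyl group. (1R,5R)-(+)-Verbenone and methyl hydrogen (R)-3-methylglutarate are taken as commercial single enantiomers.

Step 1
Reactants: 1 methyl hydrogen (R)-3-methylglutarate
Product: 3 (S)-4-methyloxan-2-one, via hydroxy acid 2 (not isolated)
Conditions: LiBH4 (2 equiv), THF, 0 °C to rt; then 2 M HCl, rt
Reagents that add atoms: none
Why: Chemoselective hydride reduction followed by acid lactonisation, in which LiBH4 reduces the methyl ester but not the lithium carboxylate, so the former ester carbon becomes the future C11 and the untouched stereocentre becomes C13 with the S configuration of the target.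

Step 2
Reactants: 3 (S)-4-methyloxan-2-one
Product: 5 methyl (R)-5-iodo-3-methylpentanoate, via silyl ester 4 (not isolated)
Conditions: Me3SiI (1.1 equiv), CH2Cl2, rt; then MeOH, rt
Reagents that add atoms: iodotrimethylsilane C[Si](C)(C)I; methanol CO
Why: Silyl iodide cleavage of a lactone, in which O-silylation and SN2 attack of iodide at the O–CH2 carbon open the ring and acidic methanol turns the silyl ester into the methyl ester, the stereocentre staying untouched (its descriptor changes only through the priority of iodine).

Step 3
Reactants: 6 (1R,5R)-(+)-verbenone; 7 5-bromopent-1-ene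
Product: 9 (1R,4R,5R)-4,6,6-trimethyl-4-(pent-4-en-1-yl)bicyclo[3.1.1]heptan-2-one, via Grignard reagent 8 (not isolated)
Conditions: 7, Mg, THF, rt to 40 °C; then CuBr·SMe2 (10 mol %), 6, THF, −40 to 0 °C; aq. NH4Cl
Reagents that add atoms: none
Why: Copper-catalysed conjugate addition of a Grignard reagent, in which the organocopper species attacks the β-carbon (C10) from the face opposite to the gem-dimethyl bridge, so the new chain (C1, C2, C3, C19) ends trans to C4 and the C20 methyl cis to it, as the trans ring fusion requires.

Step 4
Reactants: 9 conjugate adduct; 5 methyl (R)-5-iodo-3-methylpentanoate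
Product: 11 C9-alkylated bicyclic keto ester (side chain at C9 anti to the gem-dimethyl bridge, 9-epi series), via lithium enolate 10 (not isolated)
Conditions: LiN(iPr)2 (1.0 equiv), THF, −78 to 0 °C; then 5, HMPA, −78 °C to rt
Reagents that add atoms: none
Why: Ketone enolate alkylation (SN2), in which the other α-position (C7) is a bridgehead that cannot enolise (Bredt's rule), so only the C8–C9 enolate forms and forcing conditions cannot scramble the site, while the iodide enters anti to the bridge and gives a C9 configuration that step 5 corrects.

Step 5
Reactants: 11 C9-alkylated bicyclic keto ester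
Product: 14 ring B dienyl keto ester (cyclohexanone with C8=O, equatorial 9β side chain, axial 10β-methyl, equatorial pent-4-enyl at C10, equatorial isopropenyl at C5, H-5α), via tertiary iodide 12 (not isolated), via isopropenyl silyl enol ether 13 (not isolated)
Conditions: Me3SiI (1.2 equiv), CH2Cl2, −20 °C; DBU (2 equiv), −20 °C to rt; then NaOMe (3 equiv), MeOH, rt
Reagents that add atoms: none
Why: Silyl iodide fragmentation of a strained cyclobutyl ketone followed by E2 elimination and base epimerisation, in which O-silylation triggers heterolysis of the C7–C4 bond towards the tertiary C4, DBU takes a methyl proton because C5–H is shielded by the quaternary C10 and its loss would give a strained tetrasubstituted alkene, and methoxide frees the ketone and equilibrates C9 to the equatorial epimer.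

Step 6
Reactants: 14 ring B dienyl keto ester
Product: 15 A-homo alkene (trans-fused bicyclo[5.4.0]undecenone keto ester with C4(CH3)=C19H in the seven-membered ring)
Conditions: second-generation Grubbs catalyst (5 mol %), 1,4-benzoquinone (10 mol %), CH2Cl2 (0.002 M), reflux
Reagents that add atoms: none
Why: Ring-closing metathesis, which initiates at the monosubstituted alkene and closes on the isopropenyl group, the two chains being trans-diequatorial on ring B, so the trans-fused cycloheptene should form with loss of ethene and without change at any stereocentre.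

Step 7
Reactants: 15 A-homo alkene
Product: 17 4β,19β-epoxide of 15 (oxygen cis to C20, C18 methyl α), via bromohydrin 16 (not isolated)
Conditions: NBS (1.05 equiv), DME–H2O, 0 °C; then K2CO3, MeOH, rt
Reagents that add atoms: water O
Why: Bromohydrin formation and intramolecular Williamson closure, in which the bromonium ion forms on the open α face, water attacks the tertiary C4 anti (from β, Markovnikov) as in the classical route to β-epoxides of angular-methyl decalins and steroids, and the alkoxide displaces the 19α-bromide with inversion, so oxygen ends on the face that a peracid would not reach.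

Step 8
Reactants: 17 4β,19β-epoxide
Product: 18 methyl (13S)-8,19-dioxo-17-norlabdan-15-oate (ring A six-membered, axial 4β-CHO, equatorial 4α-CH3)
Conditions: MeAl(OC6H2-4-Br-2,6-tBu2)2 (2.5 equiv, made from AlMe3 and 4-bromo-2,6-di-tert-butylphenol in CH2Cl2, rt), CH2Cl2, −78 to −20 °C; then 1 M HCl
Reagents that add atoms: none
Why: The aluminium centre binds the epoxide oxygen on the β face and lengthens the tertiary C4–O bond, and as positive charge builds at C4 the C19–C3 σ bond shifts to the rear (α) lobe of C4 while C19 becomes the aluminium-bound formyl carbon (Meinwald or semipinacol rearrangement, the closest known type being the conversion of trisubstituted epoxides into α-quaternary aldehydes by this same aluminium bis(phenoxide)). Ring A is closed by this suprafacial 1,2-alkyl shift through a three-centre transition state (formally a 3-exo-tet attack of the σ bond on C4), so the ring C1–C2–C3–C19–C4–C5–C10 becomes the ring C1–C2–C3–C4–C5–C10. The only new stereocentre, C4, is formed with inversion: oxygen leaves from the β face and C3 enters from the α face, so C19 stays β (axial, cis to C20) and C18 becomes α (equatorial), the outcome being dictated by the epoxide configuration set in step 7. The step needs the alkyl shift to win over the 1,2-hydride shift that would give the A-homo C19 ketone, and two features favour this: the very large phenoxide ligands disfavour the rotamer that aligns C19–H with the empty orbital, and relief of cycloheptane strain on forming a chair cyclohexane favours contraction. The C8 ketone and the ester only bind excess Lewis acid, which is why more than two equivalents are used.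

Step 9
Reactants: 18 keto aldehyde
Product: 19 (13S)-15-methoxy-8,15-dioxo-17-norlabdan-19-oic acid
Conditions: NaClO2, NaH2PO4, 2-methylbut-2-ene, t-BuOH–H2O, rt
Reagents that add atoms: sodium chlorite [Na+].[O-]Cl=O
Why: Pinnick oxidation, which converts even hindered neopentyl aldehydes into acids under buffered conditions that leave the ketone, the ester and the non-enolisable C4 centre untouched.

Step 10
Reactants: 19 keto acid
Product: 20 (13S)-15-methoxy-15-oxolabd-8(17)-en-19-oic acid
Conditions: Ph3PCH3Br (4 equiv), NaN(SiMe3)2 (3.8 equiv), THF, 0 °C; then 19, 0 °C to reflux; then aq. citric acid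
Reagents that add atoms: methyltriphenylphosphonium bromide C[P+](c1ccccc1)(c1ccccc1)c1ccccc1.[Br-]
Why: Wittig methylenation with excess ylide, in which the first equivalent only forms the inert C19 carboxylate, the methyl ester is far less electrophilic than the C8 ketone, and any base-induced equilibration at C9 returns the already favoured equatorial epimer.

Step 11
Reactants: 20 ester acid
Product: 21 (13S)-15-hydroxylabd-8(17)-en-19-oic acid (imbricatolic acid)
Conditions: LiEt3BH (3.5 equiv), THF, 0 °C; then 1 M HCl
Reagents that add atoms: none
Why: Chemoselective hydride reduction, in which the first equivalent deprotonates the acid to a carboxylate that this reagent does not reduce, the unhindered C15 ester is reduced quickly, and the released BEt3 cannot hydroborate the exocyclic alkene.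

Step 12
Reactants: 21 imbricatolic acid; 22 stearoyl chloride
Product: 23 (13S)-15-(stearoyloxy)labd-8(17)-en-19-oic acid (target)
Conditions: 22 (1.1 equiv), pyridine (3 equiv), DMAP (5 mol %), CH2Cl2, 0 °C to rt; then aq. NaHCO3–THF, rt
Reagents that add atoms: none
Why: Acylation of an alcohol with an acid chloride, in which the only hydroxyl group is primary and open while the C19 acid is axial and neopentyl, and any mixed anhydride should be hydrolysed at its unhindered stearoyl carbonyl during the bicarbonate wash, with no stereocentre touched.

**Compound list**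

1 | methyl hydrogen (R)-3-methylglutarate | COC(=O)C[C@H](C)CC(=O)O | starting material
2 | (S)-5-hydroxy-3-methylpentanoic acid | OCC[C@H](C)CC(=O)O | intermediate
3 | (S)-4-methyloxan-2-one | C[C@H]1CCOC(=O)C1 | intermediate
4 | trimethylsilyl (R)-5-iodo-3-methylpentanoate | ICC[C@H](C)CC(=O)O[Si](C)(C)C | intermediate
5 | methyl (R)-5-iodo-3-methylpentanoate | ICC[C@H](C)CC(=O)OC | intermediate
6 | (1R,5R)-(+)-verbenone | O=C1[C@@H]2C[C@@H](C2(C)C)C(C)=C1 | starting material
7 | 5-bromopent-1-ene | C=CCCCBr | starting material
8 | pent-4-enylmagnesium bromide | C=CCCC[Mg]Br | intermediate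
9 | (1R,4R,5R)-4,6,6-trimethyl-4-(pent-4-en-1-yl)bicyclo[3.1.1]heptan-2-one | O=C1[C@@H]2C[C@@H](C2(C)C)[C@](C)(CCCC=C)C1 | intermediate
10 | lithium C8–C9 enolate of 9 | [Li+].[O-]C1=C[C@@](C)(CCCC=C)[C@H]2C[C@@H]1C2(C)C | intermediate
11 | C9-alkylated bicyclic keto ester (side chain anti to the gem-dimethyl bridge) | O=C1[C@@H]2C[C@@H](C2(C)C)[C@](C)(CCCC=C)[C@@H]1CC[C@H](C)CC(=O)OC | intermediate
12 | ring-opened tertiary iodide, C7=C8 trimethylsilyl enol ether | C[Si](C)(C)OC1=CC[C@@H](C(C)(C)I)[C@](C)(CCCC=C)[C@@H]1CC[C@H](C)CC(=O)OC | intermediate
13 | isopropenyl C7=C8 trimethylsilyl enol ether | C[Si](C)(C)OC1=CC[C@@H](C(C)=C)[C@](C)(CCCC=C)[C@@H]1CC[C@H](C)CC(=O)OC | intermediate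
14 | ring B dienyl keto ester (9β side chain, 10β-methyl, H-5α) | O=C1CC[C@@H](C(C)=C)[C@](C)(CCCC=C)[C@H]1CC[C@H](C)CC(=O)OC | intermediate
15 | A-homo alkene, C4(CH3)=C19H, trans-fused | O=C1CC[C@@H]2[C@](C)(CCCC=C2C)[C@H]1CC[C@H](C)CC(=O)OC | intermediate
16 | bromohydrin (4β-OH, 4α-CH3, 19α-Br) | O=C1CC[C@@H]2[C@](C)(CCC[C@@H](Br)[C@]2(C)O)[C@H]1CC[C@H](C)CC(=O)OC | intermediate
17 | 4β,19β-epoxide | O=C1CC[C@@H]2[C@](C)(CCC[C@@H]3O[C@]23C)[C@H]1CC[C@H](C)CC(=O)OC | intermediate
18 | methyl (13S)-8,19-dioxo-17-norlabdan-15-oate | O=C1CC[C@@H]2[C@](C)(CCC[C@]2(C)C=O)[C@H]1CC[C@H](C)CC(=O)OC | intermediate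
19 | (13S)-15-methoxy-8,15-dioxo-17-norlabdan-19-oic acid | O=C1CC[C@@H]2[C@](C)(CCC[C@]2(C)C(=O)O)[C@H]1CC[C@H](C)CC(=O)OC | intermediate
20 | (13S)-15-methoxy-15-oxolabd-8(17)-en-19-oic acid | C=C1CC[C@@H]2[C@](C)(CCC[C@]2(C)C(=O)O)[C@H]1CC[C@H](C)CC(=O)OC | intermediate
21 | (13S)-15-hydroxylabd-8(17)-en-19-oic acid | C=C1CC[C@@H]2[C@](C)(CCC[C@]2(C)C(=O)O)[C@H]1CC[C@H](C)CCO | intermediate
22 | stearoyl chloride | CCCCCCCCCCCCCCCCCC(=O)Cl | starting material
23 | (13S)-15-(stearoyloxy)labd-8(17)-en-19-oic acid | C=C1CC[C@@H]2[C@](C)(CCC[C@]2(C)C(=O)O)[C@H]1CC[C@H](C)CCOC(=O)CCCCCCCCCCCCCCCCC | target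

Total step count: 12. Longest linear sequence: 11 steps (steps 1, 2 and 4 to 12).

**Steps most likely to fail**

1. **Step 8 (key step).**
   - What may go wrong: a 1,2-hydride shift from C19 to C4, or proton loss to an allylic alcohol, may outrun the alkyl shift.
   - Fallback (halohydrin semipinacol with double inversion): it sets out from alkene 15. mCPBA in CH2Cl2 should attack the open α face and give the α-epoxide F1. LiBr with HMPA in toluene at reflux should open F1 at the tertiary C4 from the β face, giving the lithium salt of the bromohydrin F2 (4β-Br, 19α-O).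
   - In F2 the C19–H bond is gauche to C4–Br in every conformer, and only the C19–C3 bond can become antiperiplanar to it. A second inversion at C4 therefore delivers aldehyde 18, where the route is rejoined. This path leaves out steps 7 and 8 and so also covers insufficient β selectivity in step 7.

2. **Step 4.**
   - What may go wrong: SN2 attack by the neopentyl-type enolate carbon may be so slow that elimination of HI from the iodide, O-alkylation or attack on the ester takes over.
   - Fallback (an sp2 electrophile in place of the sp3 one): it sets out from iodide 5 and ketone 9. Kornblum oxidation of 5 (DMSO, NaHCO3, 100 °C) should give the aldehyde F3. Enolate 10, made from 9 as in step 4, should add to it at −78 °C to give the aldol F4.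
   - MsCl and Et3N give the mesylate F5, and DBU gives the exocyclic enone F6. Conjugate reduction with [(Ph3P)CuH]6, which leaves the terminal alkene alone, followed by brief NaOMe in MeOH, returns to 11.

3. **Step 5.**
   - What may go wrong: addition of HI to the terminal alkene, ester cleavage by the silyl iodide, hydride or alkyl shifts of the tertiary cation, or loss of regiocontrol in the elimination.
   - Fallback (the cation is trapped by acetate and the elimination is done separately): it sets out from 11. BF3·OEt2 and Zn(OAc)2 in Ac2O should cleave the cyclobutane to the enol acetate tertiary acetate F7. NaOMe in MeOH should remove both acetyl groups and equilibrate C9 to give the hydroxy ketone F8. SOCl2 in pyridine at 0 °C should dehydrate towards a methyl group and come back to the route at 14.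

**Further compounds**

F1 | step 8 | 4α,19α-epoxide of 15 | O=C1CC[C@@H]2[C@](C)(CCC[C@H]3O[C@@]23C)[C@H]1CC[C@H](C)CC(=O)OC
F2 | step 8 | bromohydrin (4β-Br, 4α-CH3, 19α-OH) | O=C1CC[C@@H]2[C@](C)(CCC[C@@H](O)[C@]2(C)Br)[C@H]1CC[C@H](C)CC(=O)OC
F3 | step 4 | methyl (S)-3-methyl-5-oxopentanoate | O=CC[C@H](C)CC(=O)OC
F4 | step 4 | aldol adduct of 10 and F3 (C11 carbinol, configuration at C11 not controlled) | O=C1[C@@H]2C[C@@H](C2(C)C)[C@](C)(CCCC=C)[C@@H]1C(O)C[C@H](C)CC(=O)OC
F5 | step 4 | C11 mesylate of F4 | O=C1[C@@H]2C[C@@H](C2(C)C)[C@](C)(CCCC=C)[C@@H]1C(OS(C)(=O)=O)C[C@H](C)CC(=O)OC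
F6 | step 4 | exocyclic C9=C11 enone (alkene geometry not controlled) | O=C1[C@@H]2C[C@@H](C2(C)C)[C@](C)(CCCC=C)C1=CC[C@H](C)CC(=O)OC
F7 | step 5 | C7=C8 enol acetate with tertiary C4 acetate | CC(=O)OC1=CC[C@@H](C(C)(C)OC(C)=O)[C@](C)(CCCC=C)[C@@H]1CC[C@H](C)CC(=O)OC
F8 | step 5 | hydroxy ketone (tertiary C4 alcohol, 9β side chain) | O=C1CC[C@@H](C(C)(C)O)[C@](C)(CCCC=C)[C@H]1CC[C@H](C)CC(=O)OC
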